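Time is what oak, the flask asked about, shows most plainly. After 30.0 min it holds 24.1% of target and gained 3 percentage points over its last 10.0 min, though 75.9% of the starting material remains.

common to all: starting material 20 mM; free catalyst 2.5 mol%

|  | second substrate | solid reagent | temperature | remark | time |
|---|---|---|---|---|---|
| oak | 0.20 equiv | 1.5 equiv | 50 °C | the very flask that is asked about, followed so far |  |
| alder | 0.20 equiv | 3 equiv | 45 °C | run made earlier |  |
| flask | 0.200 equiv | 1.50 equiv | 50 °C |  | 50 min |

- oak (time / min: target / %): 2.50: 5.6; 8.00: 14.4; 15.0: 18.7; 20.0: 21.1; 30.0: 24.1
- alder (time / min: target / %): 1.33: 3.3; 2.50: 4.5; 5.00: 10.7; 10.0: 20.6; 20.0: 32.5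

(standard deviation of a reading: 1 percentage point)

- given per volume of solution although it is solid: solid reagent
- target taken out counts as made
- steps that have been proposed: starting material + partner + free catalyst -> free catalyst + target; second substrate + partner + free catalyst -> free catalyst + second product; 2 free catalyst <-> resting dimer; solid reagent <-> partner; free catalyst -> spent catalyst
- at the start none of the solid reagent is in solution
- additions bring no volume worth counting

- target, in percent of the starting material first charged, at 50 min
- the remedy with the largest gain of target, or "none" below 2 percentage points (autumn / noon / spring / dawn / none)
- target present, with what was taken out counted in, in percent of the starting material first charged, after autumn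
- target present, with what was taken out counted in, in percent of the starting material first charged, after noon

- autumn: at 50 min raise the temperature by 15 K, then wait 1.5 h
- noon: at 50 min add free catalyst, 50.0% of the amount charged, then wait 1.5 h
- spring: change nothing and wait 1.5 h more
- dawn: at 50 min take out 90% of the target then present, then wait 1.5 h

Two chemists agree that the catalyst has stopped working, so neither expects reach from autumn, spring or dawn, none of which adds catalyst. I take now as about the last reading. They part over a fresh dose.

Both reckon in one quantity. Oak's last reading gives 0.276 of the reach, the natural logarithm of the starting material before a stretch over that after it. It is the exponent of a pseudo-first-order loss, and the reach of successive doses adds up.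

The first chemist holds that a dose's reach follows its amount of catalyst. Noon's dose then has 0.138, which takes 9.8 points of the starting material left.

The second objects that no solid reagent is in solution at the start, so [partner] starts from nothing and the earliest catalyst works in a thin solution. Oak had 59.8% of its last reading by 8.00 min, while alder, at 45 °C, still gained as fast between 5.00 min and 10.0 min as before. If [partner] grows steadily, a dose at 50 min meets 6.25 times what oak's charge met, taking that charge as working up to 8.00 min; this factor is a rough estimate. The dose's reach becomes 0.862.

Now the two ends are joined. A small reach takes the starting material left times the reach, a large one takes what is left, and the exponential runs between them. So the gain is 44 points, for a total of 68.1%. The second grants that the first's rule is right between doses that meet the same [partner] at the same temperature.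

The forecast takes the first side, a little above that side's figure as reckoned here: 26% now, noon best, 27% after autumn and 36% after noon, on the ground that “Total product scales with catalyst charged, even through the dimer.”

The flask gives 20.6% at 50 min, which is 3.5 points under oak's last reading, more than its scatter. Autumn ends at 20.6%, a gain of 0 points, and spring and dawn gain 0 points and 0 points. Noon reaches 66.6%, a gain of 46 points, so the best remedy is noon.

    starting material + partner + free catalyst → free catalyst + target (k = 5.21 × 10⁵ L² mol⁻² min⁻¹, Ea = 31.0 kJ mol⁻¹)
    second substrate + partner + free catalyst → free catalyst + second product (k = 1.19 × 10⁵ L² mol⁻² min⁻¹, Ea = 36.0 kJ mol⁻¹)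
    2 free catalyst ⇌ resting dimer, settled at all times (K = 560 L mol⁻¹, ΔH = −23.0 kJ mol⁻¹)
    solid reagent ⇌ partner, rate k4*(cs4 - [partner]) while solid is left; crystals form when [partner] > cs4 (solubility = 9.30 mM, k = 0.0579 min⁻¹)
    free catalyst → spent catalyst (k = 0.399 min⁻¹, Ea = 88.0 kJ mol⁻¹)
    (constants at 50 °C)

In the flask free catalyst has a half-life of 1.7 min at 13.1 min, while the solid reagent takes 13.1 min for half of its going into solution up to 50 min, and [partner] stands at 0.453 mM at 5.00 min, with 80.5% of the catalyst spent, against 8.44 mM at 50.0 min. Oak's reach read 0.276 and the flask's first charge shows 0.231; the noon dose shows 0.866 against the 0.862 reckoned, and a neighbour flask run at 25 °C shows 2.53 by 50.0 min.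

Readings and results come from a simulation for an exercise; noise was put on by code.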